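**Decay exponent.** The ratio of the logarithmic fall of other mono adduct to that of mono adduct in spring, between 1.33 min and 6.00 min, is the decay exponent 2.22; its late reading of other mono adduct carries the full scatter. We take reagent to consume both adducts, so that its history stands in both falls and cancels in the ratio. Other mono adduct then falls as the fall of mono adduct raised to this exponent.

the same everywhere: starting material 0.10 M

|  | reagent | remark | time |
|---|---|---|---|
| autumn | 0.027 M | run made earlier |  |
| spring | 0.32 M | run made earlier |  |
| north-east | 0.400 M |  | 10 min |
| north-west | 0.0500 M |  | 10 min |

| run | time / min | other mono adduct / % | mono adduct / % |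
|---|---|---|---|
| autumn | 1.33 | 1.8 | 9.0 |
| autumn | 3.00 | 1.9 | 11.2 |
| autumn | 4.00 | 2.3 | 12.7 |
| autumn | 6.00 | 2.3 | 14.1 |
| autumn | 8.00 | 2.2 | 14.1 |
| autumn | 10.0 | 1.9 | 14.6 |
| spring | 1.33 | 6.3 | 47.3 |
| spring | 3.00 | 4.7 | 38.5 |
| spring | 4.00 | 3.5 | 33.1 |
| spring | 6.00 | 1.3 | 23.2 |
| spring | 8.00 | 0.9 | 16.3 |
| spring | 10.0 | 0.6 | 12.4 |

(scatter of a reading: 0.5 percentage points)
- which of these holds the largest part of the starting material at the end of north-east (other mono adduct / double product / mono adduct / starting material)
- which of these holds the largest part of the starting material at the end of north-west (other mono adduct / double product / mono adduct / starting material)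
- amount of other mono adduct at the end of north-east, in percent of the starting material charged
- the numbers in the tables scatter by 0.5 percentage points (one standard deviation)

**North-east reckoning.** We expect about 0.250 M of reagent standing in north-east, against 0.170 M in spring, so its exposure is 1.47 times that of spring. From the first spring reading, our north-east mono adduct ends near 6.60% of the charge. The exponent then gives 0.0804% of other mono adduct. Keep the flask closed and add no reagent, since this reckoning rests on the charge as it stands.

**The forecast.** It gives double product for north-east, starting material for north-west and 0.25%, above our figure, with “Double product dominates at about 90%”.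

**The result.** North-east ends with 0.117% of other mono adduct and mostly double product, at 74.8%; of the four species asked, north-west holds the largest part as mono adduct, at 23.0%, while homo dimer holds 64.4% of the charge there.

    starting material + reagent → mono adduct + by-product (k = 0.0870 /M/s)
    starting material + reagent → other mono adduct + by-product (k = 0.0160 /M/s)
    reagent + mono adduct → double product + by-product (k = 0.0150 /M/s)
    reagent + other mono adduct → double product + by-product (k = 0.0310 /M/s)
    2 starting material → homo dimer (k = 0.0890 /M/s)

**Second use.** North-east's mono adduct stood at 7.04%, and the exponent turns that into 0.0927% of other mono adduct. The neighbour charged with 0.040 M of starting material ended with 4.25% of mono adduct, which the exponent turns into 0.0302%; that neighbour held 0.0363%.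

The readings are simulated with constants of no real substance, noise included.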